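The cyclohexene ring of the target (C1 = alkene carbon bearing the side chain, C2 = CH, C3 = CH2, C4 = CHCl, C5 = CMe2, C6 = CHBr) is a Diels–Alder retron. Cutting C3–C4 and C5–C6, on either side of the C1=C2 double bond, gives a (Z)-bromodiene that already carries the chlorinated side chain and (E)-3-chloro-2-methylpropenal. A catalytic enantioselective [4+2] cycloaddition forms both bonds at once and translates alkene geometries into the trans C4–Cl/C6–Br pair; the formyl group on C5 is a temporary activator, later reduced to the second methyl. The diene comes from (S)-glyceraldehyde acetonide by anti-carbomagnesiation/bromination and invertive chlorination.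

Key step: step 7

Assumption: (S)-glyceraldehyde acetonide 1 is taken as a commercial chiral-pool material (it is also one oxidation away from commercial (R)-solketal), and 3-(dimethylamino)-2-methylprop-2-enal 8 as commercial.

Step 1
Reactants: 1 (S)-2,2-dimethyl-1,3-dioxolane-4-carbaldehyde
Product: 2 (R)-4-ethynyl-2,2-dimethyl-1,3-dioxolane
Conditions: dimethyl (1-diazo-2-oxopropyl)phosphonate, K2CO3, MeOH, 0 °C → rt
Reagents that add atoms: dimethyl (1-diazo-2-oxopropyl)phosphonate, COP(=O)(OC)C(=[N+]=[N-])C(C)=O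
Why: Seyferth–Gilbert homologation with the in situ generated diazomethylphosphonate should convert the aldehyde into the terminal alkyne under mild carbonate conditions that leave the α-alkoxy stereocentre, bought with 1, untouched (only its descriptor changes).

Step 2
Reactants: 2 (R)-4-ethynyl-2,2-dimethyl-1,3-dioxolane
Product: 3 (R)-but-3-yne-1,2-diol
Conditions: AcOH/H2O (4:1), 40 °C
Reagents that add atoms: none
Why: Acid-catalysed hydrolysis of the isopropylidene acetal should free the diol without touching the alkyne or the stereocentre.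

Step 3
Reactants: 3 (R)-but-3-yne-1,2-diol
Product: 4 (R)-1-[(tert-butyldiphenylsilyl)oxy]but-3-yn-2-ol
Conditions: TBDPSCl (1.05 equiv), imidazole, CH2Cl2, 0 °C
Reagents that add atoms: tert-butyl(chloro)diphenylsilane, CC(C)(C)[Si](Cl)(c1ccccc1)c1ccccc1
Why: Silylation with the bulky chlorosilane should be selective for the primary hydroxyl of the 1,2-diol and leaves the propargylic OH free to direct the next step.

Step 4
Reactants: 4 (R)-1-[(tert-butyldiphenylsilyl)oxy]but-3-yn-2-ol
Product: 6 (2R,3Z)-4-bromo-1-[(tert-butyldiphenylsilyl)oxy]-3-ethenylbut-3-en-2-ol, via alkenylmagnesium chelate 5 (not isolated)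
Conditions: CH2=CHMgCl (3.5 equiv), THF, 0 °C → reflux; then NBS, −78 → 0 °C; aq. NH4Cl
Reagents that add atoms: vinylmagnesium chloride, C=C[Mg]Cl; N-bromosuccinimide, BrN1C(=O)CCC1=O
Why: Alkoxide-directed anti-carbomagnesiation of the propargylic alcohol should deliver vinyl to the proximal alkyne carbon and magnesium to the terminal carbon inside a five-membered chelate, so that bromination of the C–Mg bond with retention places Br cis to the carbinol carbon (Z) and trans to the new vinyl group.

Step 5
Reactants: 6 (2R,3Z)-4-bromo-1-[(tert-butyldiphenylsilyl)oxy]-3-ethenylbut-3-en-2-ol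
Product: 7 tert-butyl{[(2S,3Z)-4-bromo-2-chloro-3-ethenylbut-3-en-1-yl]oxy}diphenylsilane
Conditions: PPh3, hexachloroacetone, CH2Cl2, −20 → 0 °C
Reagents that add atoms: hexachloroacetone, ClC(Cl)(Cl)C(=O)C(Cl)(Cl)Cl
Why: Appel-type chlorination of the secondary allylic alcohol should proceed by SN2 displacement of the alkoxyphosphonium ion with inversion and without allylic transposition, setting the (S)-configured C–Cl centre of the side chain.

Step 6
Reactants: 8 (E)-3-(dimethylamino)-2-methylprop-2-enal
Product: 10 (E)-3-chloro-2-methylprop-2-enal, via chloroiminium chloride 9 (not isolated)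
Conditions: (COCl)2, CH2Cl2, 0 °C; then ice-water; distillation
Reagents that add atoms: oxalyl chloride, ClC(=O)C(=O)Cl; water, O
Why: Oxalyl chloride should convert the vinylogous formamide into a vinylogous Vilsmeier (chloroiminium) salt whose hydrolysis gives the β-chlorovinyl aldehyde, the extended E isomer (Cl trans to CHO) being the one expected to dominate and taken on after distillation.

Step 7
Reactants: 7 tert-butyl{[(2S,3Z)-4-bromo-2-chloro-3-ethenylbut-3-en-1-yl]oxy}diphenylsilane; 10 (E)-3-chloro-2-methylprop-2-enal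
Product: 11 (1S,2R,6R)-2-bromo-3-[(1S)-2-[(tert-butyldiphenylsilyl)oxy]-1-chloroethyl]-6-chloro-1-methylcyclohex-3-ene-1-carbaldehyde
Conditions: (S)-3,3-diphenyl-1-(o-tolyl)tetrahydro-1H,3H-pyrrolo[1,2-c][1,3,2]oxazaborole (20 mol%), Tf2NH (18 mol%), CH2Cl2, −78 → −20 °C
Reagents that add atoms: none
Why: The N-protonated oxazaborolidine binds the s-trans enal 10 through boron and a formyl C–H···O contact and lowers its LUMO, so that a concerted, asynchronous [4+2] cycloaddition with diene 7 forms C3–C4 (CH2 to CHCl) slightly ahead of C5–C6 (CMe(CHO) to CHBr); the closest known reaction is the cationic-oxazaborolidine-catalysed Diels–Alder reaction of 2-methylacrolein and related α-substituted enals with acyclic dienes. The cyclohexene ring is closed by intermolecular π4s+π2s cycloaddition, both bonds being formed suprafacially on each partner, not by cyclisation of a tethered chain. The C–Cl centre follows from the E geometry of 10 (Cl trans to CHO, hence exo), and the C–Br centre from the Z ("outside") bromide of 7 together with the endo orientation of the formyl group, which places Br cis to CHO and trans to Cl; the quaternary carbon is stereogenic only until step 9. The absolute sense is set by the catalyst, whose phenyl group is expected to shield the C2-Re face of the bound enal so that the diene adds to the C2-Si face, and it should be matched by the diene, in which A(1,3) strain with the cis bromine holds the side-chain C–H in the diene plane and leaves open the face that carries the small Cl, anti to CH2OTBDPS. The step needs "ortho" regiochemistry with respect to bromine (chlorinated β-carbon to the CH2 terminus), which is favoured by the unhindered CH2 terminus, by lone-pair donation from Br and by the inductively deactivated substituent on the internal diene carbon, and it needs endo over exo selectivity, which a Lewis-acid-bound formyl group normally secures with acyclic dienes.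

Step 8
Reactants: 11 (1S,2R,6R)-2-bromo-3-[(1S)-2-[(tert-butyldiphenylsilyl)oxy]-1-chloroethyl]-6-chloro-1-methylcyclohex-3-ene-1-carbaldehyde
Product: 12 N'-[(E)-{(1S,2R,6R)-2-bromo-3-[(1S)-2-[(tert-butyldiphenylsilyl)oxy]-1-chloroethyl]-6-chloro-1-methylcyclohex-3-en-1-yl}methylidene]-4-methylbenzenesulfonohydrazide
Conditions: TsNHNH2, cat. AcOH, THF, rt → 40 °C
Reagents that add atoms: 4-methylbenzenesulfonohydrazide, Cc1ccc(cc1)S(=O)(=O)NN
Why: Condensation of the aldehyde with tosylhydrazide should give the tosylhydrazone, and because the α-carbon is quaternary neither epimerisation nor β-elimination of the halides can occur.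

Step 9
Reactants: 12 N'-[(E)-{(1S,2R,6R)-2-bromo-3-[(1S)-2-[(tert-butyldiphenylsilyl)oxy]-1-chloroethyl]-6-chloro-1-methylcyclohex-3-en-1-yl}methylidene]-4-methylbenzenesulfonohydrazide
Product: 15 tert-butyl{(2S)-2-[(4R,6S)-6-bromo-4-chloro-5,5-dimethylcyclohex-1-en-1-yl]-2-chloroethoxy}diphenylsilane, via N-boryl tosylhydrazine 13 (not isolated), via monoalkyl diazene 14 (not isolated)
Conditions: catecholborane, CHCl3, 0 °C; then NaOAc·3H2O, reflux
Reagents that add atoms: none
Why: Caglioti-type reduction of the tosylhydrazone, in which catecholborane hydroborates the C=N bond and acetate then triggers loss of sulfinate and dinitrogen from the diazene, should turn the formyl carbon into the second methyl group under non-basic, non-radical-chain conditions that spare the alkyl halides, the alkene and the silyl ether.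

Step 10
Reactants: 15 tert-butyl{(2S)-2-[(4R,6S)-6-bromo-4-chloro-5,5-dimethylcyclohex-1-en-1-yl]-2-chloroethoxy}diphenylsilane
Product: 16 (2S)-2-[(4R,6S)-6-bromo-4-chloro-5,5-dimethylcyclohex-1-en-1-yl]-2-chloroethan-1-ol
Conditions: HF·pyridine, THF/pyridine, 0 °C → rt
Reagents that add atoms: none
Why: Acidic fluoride should cleave the primary silyl ether without the basicity that could eliminate or displace the allylic halides.

Step 11
Reactants: 16 (2S)-2-[(4R,6S)-6-bromo-4-chloro-5,5-dimethylcyclohex-1-en-1-yl]-2-chloroethan-1-ol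
Product: 17 (4R,6S)-6-bromo-1-[(1S)-2-bromo-1-chloroethyl]-4-chloro-5,5-dimethylcyclohex-1-ene
Conditions: CBr4, PPh3, CH2Cl2, 0 °C
Reagents that add atoms: tetrabromomethane, BrC(Br)(Br)Br
Why: Appel bromination should convert the primary alcohol into the bromide by SN2 displacement at a non-stereogenic carbon, the neighbouring secondary chloride being a poor participating group.

Compound list
1 | (S)-2,2-dimethyl-1,3-dioxolane-4-carbaldehyde | O=C[C@@H]1COC(C)(C)O1 | starting material
2 | (R)-4-ethynyl-2,2-dimethyl-1,3-dioxolane | C#C[C@@H]1COC(C)(C)O1 | intermediate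
3 | (R)-but-3-yne-1,2-diol | C#C[C@@H](O)CO | intermediate
4 | (R)-1-[(tert-butyldiphenylsilyl)oxy]but-3-yn-2-ol | C#C[C@@H](O)CO[Si](c1ccccc1)(c1ccccc1)C(C)(C)C | intermediate
5 | (5R)-5-{[(tert-butyldiphenylsilyl)oxy]methyl}-4-ethenyl-2,5-dihydro-1,2-oxamagnesole (alkenylmagnesium chelate) | C=CC1=C[Mg]O[C@H]1CO[Si](c1ccccc1)(c1ccccc1)C(C)(C)C | intermediate (not isolated)
6 | (2R,3Z)-4-bromo-1-[(tert-butyldiphenylsilyl)oxy]-3-ethenylbut-3-en-2-ol | Br/C=C(/C=C)[C@@H](O)CO[Si](c1ccccc1)(c1ccccc1)C(C)(C)C | intermediate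
7 | tert-butyl{[(2S,3Z)-4-bromo-2-chloro-3-ethenylbut-3-en-1-yl]oxy}diphenylsilane | Br/C=C(/C=C)[C@H](Cl)CO[Si](c1ccccc1)(c1ccccc1)C(C)(C)C | intermediate
8 | (E)-3-(dimethylamino)-2-methylprop-2-enal | CN(C)/C=C(\C)C=O | starting material
9 | N-[(2E)-3-chloro-2-methylprop-2-en-1-ylidene]-N-methylmethanaminium chloride | C[N+](C)=C/C(C)=C/Cl.[Cl-] | intermediate (not isolated)
10 | (E)-3-chloro-2-methylprop-2-enal | Cl/C=C(\C)C=O | intermediate
11 | (1S,2R,6R)-2-bromo-3-[(1S)-2-[(tert-butyldiphenylsilyl)oxy]-1-chloroethyl]-6-chloro-1-methylcyclohex-3-ene-1-carbaldehyde | O=C[C@@]1(C)[C@H](Cl)CC=C([C@H](Cl)CO[Si](c2ccccc2)(c2ccccc2)C(C)(C)C)[C@H]1Br | intermediate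
12 | N'-[(E)-{(1S,2R,6R)-2-bromo-3-[(1S)-2-[(tert-butyldiphenylsilyl)oxy]-1-chloroethyl]-6-chloro-1-methylcyclohex-3-en-1-yl}methylidene]-4-methylbenzenesulfonohydrazide | Cc1ccc(cc1)S(=O)(=O)N/N=C/[C@@]1(C)[C@H](Cl)CC=C([C@H](Cl)CO[Si](c2ccccc2)(c2ccccc2)C(C)(C)C)[C@H]1Br | intermediate
13 | N'-(1,3,2-benzodioxaborol-2-yl)-N'-{[(1S,2R,6R)-2-bromo-3-[(1S)-2-[(tert-butyldiphenylsilyl)oxy]-1-chloroethyl]-6-chloro-1-methylcyclohex-3-en-1-yl]methyl}-4-methylbenzenesulfonohydrazide | Cc1ccc(cc1)S(=O)(=O)NN(C[C@@]1(C)[C@H](Cl)CC=C([C@H](Cl)CO[Si](c2ccccc2)(c2ccccc2)C(C)(C)C)[C@H]1Br)B1Oc2ccccc2O1 | intermediate (not isolated)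
14 | {[(1S,2R,6R)-2-bromo-3-[(1S)-2-[(tert-butyldiphenylsilyl)oxy]-1-chloroethyl]-6-chloro-1-methylcyclohex-3-en-1-yl]methyl}diazene | N=NC[C@@]1(C)[C@H](Cl)CC=C([C@H](Cl)CO[Si](c2ccccc2)(c2ccccc2)C(C)(C)C)[C@H]1Br | intermediate (not isolated)
15 | tert-butyl{(2S)-2-[(4R,6S)-6-bromo-4-chloro-5,5-dimethylcyclohex-1-en-1-yl]-2-chloroethoxy}diphenylsilane | CC1(C)[C@H](Cl)CC=C([C@H](Cl)CO[Si](c2ccccc2)(c2ccccc2)C(C)(C)C)[C@H]1Br | intermediate
16 | (2S)-2-[(4R,6S)-6-bromo-4-chloro-5,5-dimethylcyclohex-1-en-1-yl]-2-chloroethan-1-ol | CC1(C)[C@H](Cl)CC=C([C@H](Cl)CO)[C@H]1Br | intermediate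
17 | (4R,6S)-6-bromo-1-[(1S)-2-bromo-1-chloroethyl]-4-chloro-5,5-dimethylcyclohex-1-ene | CC1(C)[C@H](Cl)CC=C([C@H](Cl)CBr)[C@H]1Br | target

Total step count: 11. Longest linear sequence: 10 (steps 1–5 and 7–11); step 6 prepares the dienophile.

Steps most likely to fail

1. Step 7. The halogen-deactivated diene may react too slowly with the trisubstituted enal at the temperatures the catalyst tolerates, and regio- or endo-selectivity may erode on warming. The fallback is a cationic Diels–Alder reaction through a chiral acetal. It sets out from 10, which is acetalised with anti-pentane-2,4-diol (its enantiomer chosen to lead to 11; PPTS, benzene, azeotropic removal of water) to give 2-[(E)-1-chloroprop-1-en-2-yl]-trans-4,6-dimethyl-1,3-dioxane F1. Its ring-opened vinyl oxocarbenium ion (cat. Me3SiOTf, CH2Cl2, −78 °C) is a much stronger dienophile and should add to diene 7 with the same ortho and endo preferences, now under auxiliary control reinforced by the bias of the diene. This gives 2-{(1S,2R,6R)-2-bromo-3-[(1S)-2-[(tert-butyldiphenylsilyl)oxy]-1-chloroethyl]-6-chloro-1-methylcyclohex-3-en-1-yl}-trans-4,6-dimethyl-1,3-dioxane F2. Hydrolysis (CF3CO2H, H2O/THF) comes back to the route at 11.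

2. Step 9 (together with the hydrazone formation that feeds it). Intramolecular N-alkylation of the sulfonylhydrazide by the allylic bromide or chloride, or side reactions while the diazene loses dinitrogen, may compete with clean reduction at the very hindered neopentyl position. The fallback sets out from 7, comes back at 15, and lets the dienophile carry both methyl groups so that the formyl-to-methyl conversion is avoided.
   - Commercial 4,4,5,5-tetramethyl-2-(2-methylprop-1-en-1-yl)-1,3,2-dioxaborolane F3 is converted with BCl3 (CH2Cl2, −78 → 0 °C) into dichloro(2-methylprop-1-en-1-yl)borane F4.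
   - Its boron-activated [4+2] cycloaddition with 7 (CH2Cl2, rt) should place boron on the carbon that joins the CH2 terminus, endo and therefore cis to Br, on the diene face anti to CH2OTBDPS. This gives dichloro{(1S,5S)-5-bromo-4-[(1S)-2-[(tert-butyldiphenylsilyl)oxy]-1-chloroethyl]-6,6-dimethylcyclohex-3-en-1-yl}borane F5.
   - Pinacol and Et3N turn it into 2-{(1S,5S)-5-bromo-4-[(1S)-2-[(tert-butyldiphenylsilyl)oxy]-1-chloroethyl]-6,6-dimethylcyclohex-3-en-1-yl}-4,4,5,5-tetramethyl-1,3,2-dioxaborolane F6.
   - 3,5-Bis(trifluoromethyl)phenyllithium (THF, −78 °C) adds to boron to give the lithium aryl(alkyl)boronate complex F7.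
   - Trichloroisocyanuric acid then chlorinates F7 with inversion at carbon, placing Cl trans to Br and giving 15 directly.

3. Step 5. Ionisation of the dienylic alkoxyphosphonium ion (partial loss of configuration) or attack with allylic shift may accompany the direct displacement. The fallback separates activation from displacement. It sets out from 6, which is converted (MsCl, Et3N, CH2Cl2, −20 °C) into (2R,3Z)-4-bromo-1-[(tert-butyldiphenylsilyl)oxy]-3-ethenylbut-3-en-2-yl methanesulfonate F8. Displacement with Bu4NCl in acetone at 0 °C → rt (SN2, inversion, soluble chloride in a weakly ionising medium) comes back at 7.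

Further compounds
F1 | step 7 | 2-[(E)-1-chloroprop-1-en-2-yl]-trans-4,6-dimethyl-1,3-dioxane (one enantiomer; configuration of the diol auxiliary not encoded in the SMILES of F1 and F2) | Cl/C=C(\C)C1OC(C)CC(C)O1
F2 | step 7 | 2-{(1S,2R,6R)-2-bromo-3-[(1S)-2-[(tert-butyldiphenylsilyl)oxy]-1-chloroethyl]-6-chloro-1-methylcyclohex-3-en-1-yl}-trans-4,6-dimethyl-1,3-dioxane | CC1CC(C)OC(O1)[C@@]1(C)[C@H](Cl)CC=C([C@H](Cl)CO[Si](c2ccccc2)(c2ccccc2)C(C)(C)C)[C@H]1Br
F3 | step 9 | 4,4,5,5-tetramethyl-2-(2-methylprop-1-en-1-yl)-1,3,2-dioxaborolane | CC(C)=CB1OC(C)(C)C(C)(C)O1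
F4 | step 9 | dichloro(2-methylprop-1-en-1-yl)borane | CC(C)=CB(Cl)Cl
F5 | step 9 | dichloro{(1S,5S)-5-bromo-4-[(1S)-2-[(tert-butyldiphenylsilyl)oxy]-1-chloroethyl]-6,6-dimethylcyclohex-3-en-1-yl}borane | CC1(C)[C@@H](B(Cl)Cl)CC=C([C@H](Cl)CO[Si](c2ccccc2)(c2ccccc2)C(C)(C)C)[C@H]1Br
F6 | step 9 | 2-{(1S,5S)-5-bromo-4-[(1S)-2-[(tert-butyldiphenylsilyl)oxy]-1-chloroethyl]-6,6-dimethylcyclohex-3-en-1-yl}-4,4,5,5-tetramethyl-1,3,2-dioxaborolane | CC1(C)[C@@H](B2OC(C)(C)C(C)(C)O2)CC=C([C@H](Cl)CO[Si](c2ccccc2)(c2ccccc2)C(C)(C)C)[C@H]1Br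
F7 | step 9 | lithium [3,5-bis(trifluoromethyl)phenyl]{(1S,5S)-5-bromo-4-[(1S)-2-[(tert-butyldiphenylsilyl)oxy]-1-chloroethyl]-6,6-dimethylcyclohex-3-en-1-yl}(pinacolato)borate | [Li+].CC1(C)[C@@H]([B-]2(OC(C)(C)C(C)(C)O2)c2cc(cc(c2)C(F)(F)F)C(F)(F)F)CC=C([C@H](Cl)CO[Si](c2ccccc2)(c2ccccc2)C(C)(C)C)[C@H]1Br
F8 | step 5 | (2R,3Z)-4-bromo-1-[(tert-butyldiphenylsilyl)oxy]-3-ethenylbut-3-en-2-yl methanesulfonate | Br/C=C(/C=C)[C@@H](OS(C)(=O)=O)CO[Si](c1ccccc1)(c1ccccc1)C(C)(C)C
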